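Slowness is the oddity of the grey run: from 5.00 h to 8.00 h the target creeps from 43 % to 46 %, while 51 % of the electrophile still stands in the flask. In each flask the electrophile is fed into the nucleophile, and the gas dissolves as free base.

| setting | grey | teal | cedar | ash |
|---|---|---|---|---|
| electrophile | 0.050 M (fed, over 1.5 h) | 0.050 M (fed, over 1.5 h) | 0.050 M (fed, over 1.5 h) | 0.050 M (fed, over 1.5 h) |
| nucleophile | 0.89 equiv | 1.7 equiv | 1.50 equiv | 2.00 equiv |
| gas | 20 mM (held) | 20 mM (held) | 20 mM (held) | 20 mM (held) |
| remark | run made earlier | run made earlier |  |  |
| time |  |  | 12 h | 12 h |

| run | time / h | electrophile / % | target / % |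
|---|---|---|---|
| grey | 0.500 | 30 | 1 |
| grey | 1.50 | 77 | 25 |
| grey | 3.00 | 65 | 36 |
| grey | 5.00 | 55 | 43 |
| grey | 6.00 | 55 | 43 |
| grey | 8.00 | 51 | 46 |
| teal | 1.33 | 52 | 33 |
| teal | 3.00 | 38 | 62 |
| teal | 4.00 | 29 | 70 |
| teal | 6.00 | 25 | 77 |
| teal | 8.00 | 20 | 82 |

(each reading ± 2 percentage points)

- part of the electrophile that has reacted at the end, cedar
- part of the electrophile that has reacted at the end, ash
- what raising the equivalents of nucleophile from its lowest to its highest value here does to the part of the electrophile that has reacted (changes below 5 percentage points count as none) (it falls / no change / it rises)

- at the start none of free base is dissolved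
- steps under discussion: electrophile + nucleophile -> acid set free + target; nucleophile + acid set free <-> protonated nucleophile; acid set free + free base <-> salt of the base; target -> over-reaction product; gas <-> free base
- percentages count the whole charge, also what has not yet gone in

The grey numbers do not seem to go together. By the count of the first step, 0.89 equiv of nucleophile should carry the reaction to 89.0 %, yet the target reads 46 %.

Following one molecule of nucleophile clears this up. At its fork it either attacks an electrophile, which sets an acid free, or it catches such an acid and becomes protonated nucleophile, which the readings suggest no longer attacks. So, as long as every acid pairs with nucleophile, each electrophile that reacts costs two nucleophile. Counted twice, the nucleophile is the limiting reagent in cedar.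

Call C the reacted share at which free nucleophile is used up if every acid pairs with it, which is half its equivalents: 75.0 % for cedar. The same reckoning gives 44.5 % for grey, close to its reading, and 85.0 % for teal, whose target reads 82 % and is still climbing. For ash, C is 100 %, so it sets no mark below the whole charge, and the time allowed must give that number.

The forecast, holding that “each electrophile consumed uses two nucleophile”, gives 77 % for cedar and 94 % for ash, and on the trend says: it rises.

The simulation gives 76.2 % for cedar and 92.9 % for ash, and the answer on the trend is: it rises, by 17 percentage points.

    electrophile + nucleophile → acid set free + target (k = 0.00310 L mol⁻¹ s⁻¹)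
    nucleophile + acid set free ⇌ protonated nucleophile, settled at all times (K = 22000 L mol⁻¹)
    acid set free + free base ⇌ salt of the base, settled at all times (K = 170 L mol⁻¹)
    target → over-reaction product (k = 3.60 × 10⁻⁷ s⁻¹)
    gas ⇌ free base, rate k5*(csat - [free base]) (kL = 0.00260 s⁻¹)

The difference in equivalents of nucleophile may be called the main reason that ash ends above cedar: ash set back to the equivalents of cedar gives 76.2 % instead of 92.9 %. The pairing of nucleophile with acid set free is part of that gap, which shrinks from 17 points to 1.4 points with the pairing taken away. Cedar ends at 76.2 % beside its C of 75.0 %, and the neighbour of cedar with 0.600 equiv has a C of 30.0 % and reaches 34.5 %, with 1.7 % of its nucleophile still free.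

All runs were generated by integration for substances that don't exist.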